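**Retrosynthetic overview**

1. Target 19 ⇐ methyl ester 18 ⇐ hydroxymethyl ester 15 ⇐ cis-fused peroxy-lactone 14: the C4 methyl is carried as a CH2–O arm tied to the C3 acetic acid arm as a δ-lactone, which is later opened, deoxygenated and saponified.
2. Key disconnection 14 ⇒ ozonide ester 12: one Lewis-acid operation inserts the C3–O–O unit of a 1,2,4-trioxolane into the C4–C6 σ bond of a cyclopropane, forming C3–C4 and O1–C6 (formal [3+3], strain release of both small rings).
3. Enabling feature: in the 1,2-dioxane ring (O1, O2, C3, C4, C5, C6) the peroxide-bearing C3 is at the acetal level and can become a peroxycarbenium carbon, quaternary C6 can carry positive charge, and C4 and C6 are 1,3-related across the C5 methylene, so C4–C5–C6 is a ring-opened cyclopropane. The cis C3 arm/C4 methyl pair allows the lactone tether that steers the electrophile to C4.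
4. 12 ⇐ cyclopropylmethanol 9 + but-3-enoic acid (ester, then ozonolysis); 9 ⇐ Z-allylic alcohol 8 by dioxaborolane-controlled Simmons–Smith cyclopropanation; 8 ⇐ (R)-citronellal + 6-phenylhex-1-ene.
5. Ring order: cyclopropane (step 7), 1,2,4-trioxolane (step 9), then δ-lactone and 1,2-dioxane together (step 10); the lactone is opened in step 11.

Key step: step 10

Remark (assumption): the tethered peroxycarbenium ion is taken to add to the cyclopropane at the C–C edge with retention at both carbons; the Z-alcohol 8 (CH2O arm cis to the long chain) is chosen on that basis.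

**Route**

Step 1
Reactants: 1 (R)-citronellal [(3R)-3,7-dimethyloct-6-enal]; 2 6-phenylhex-1-ene
Product: 3 (3R,6E)-3-methyl-11-phenylundec-6-enal (E/Z mixture acceptable)
Conditions: second-generation Grubbs catalyst RuCl2(=CHPh)(PCy3)(H2IMes) (3 mol %), 2 (3 equiv), CH2Cl2, 40 °C
Reagents that add atoms: none
Why: Olefin cross-metathesis of the prenyl-type trisubstituted alkene with the terminal alkene should exchange the isopropylidene end for the phenylalkylidene end with loss of volatile isobutene, leaving the aldehyde and the stereocenter untouched; the alkene geometry is irrelevant because step 2 saturates it.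

Step 2
Reactants: 3 (3R,6E)-3-methyl-11-phenylundec-6-enal
Product: 4 (3R)-3-methyl-11-phenylundecanal
Conditions: H2 (1 atm), Pd/C (5 %), EtOAc, rt
Reagents that add atoms: none
Why: Heterogeneous catalytic hydrogenation should saturate the disubstituted alkene much faster than it touches the aliphatic aldehyde or the arene.

Step 3
Reactants: 4 (3R)-3-methyl-11-phenylundecanal
Product: 5 (4R)-4-methyl-12-phenyldodec-1-yne
Conditions: dimethyl (1-diazo-2-oxopropyl)phosphonate, K2CO3, MeOH, 0 °C → rt
Reagents that add atoms: dimethyl (1-diazo-2-oxopropyl)phosphonate, COP(=O)(OC)C(=[N+]=[N-])C(C)=O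
Why: Ohira–Bestmann (Seyferth–Gilbert) homologation should convert the aldehyde into the terminal alkyne under mild base; the stereocenter is β to the carbonyl and cannot epimerise.

Step 4
Reactants: 5 (4R)-4-methyl-12-phenyldodec-1-yne
Product: 6 methyl (5R)-5-methyl-13-phenyltridec-2-ynoate
Conditions: nBuLi, THF, −78 °C; then ClCO2Me, −78 °C → 0 °C
Reagents that add atoms: methyl chloroformate, COC(=O)Cl
Why: C-acylation of the lithium acetylide with a chloroformate is the standard route to 2-alkynoates.

Step 5
Reactants: 6 methyl (5R)-5-methyl-13-phenyltridec-2-ynoate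
Product: 7 methyl (2Z,5R)-3,5-dimethyl-13-phenyltridec-2-enoate
Conditions: Me2CuLi (from MeLi and CuI), THF, −78 °C; MeOH then aq NH4Cl at −78 °C
Reagents that add atoms: lithium dimethylcuprate, [Li+].C[Cu-]C
Why: syn-Carbocupration (conjugate addition) of the Gilman reagent to the 2-alkynoate with protonation at low temperature should place the new methyl trans to the ester, so the ester ends cis to the chain (Z alkene).

Step 6
Reactants: 7 methyl (2Z,5R)-3,5-dimethyl-13-phenyltridec-2-enoate
Product: 8 (2Z,5R)-3,5-dimethyl-13-phenyltridec-2-en-1-ol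
Conditions: iBu2AlH (2.2 equiv), CH2Cl2, −78 °C → 0 °C; Rochelle salt work-up
Reagents that add atoms: none
Why: 1,2-Reduction of the enoate with an aluminium hydride should give the allylic alcohol with the alkene geometry retained.

Step 7
Reactants: 8 (2Z,5R)-3,5-dimethyl-13-phenyltridec-2-en-1-ol
Product: 9 [(1S,2R)-2-methyl-2-[(2R)-2-methyl-10-phenyldecyl]cyclopropyl]methanol
Conditions: Zn(CH2I)2·DME (from Et2Zn, CH2I2, DME), (4R,5R)-2-butyl-N,N,N',N'-tetramethyl-1,3,2-dioxaborolane-4,5-dicarboxamide (1.2 equiv), CH2Cl2, −10 °C → rt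
Reagents that add atoms: diiodomethane, ICI
Why: Charette asymmetric Simmons–Smith cyclopropanation: the zinc alkoxide bound to the chiral dioxaborolane should deliver CH2 to one alkene face, and the stereospecific syn addition keeps the CH2OH arm cis to the long chain, setting both ring carbons as (1S,2R).

Step 8
Reactants: 9 [(1S,2R)-2-methyl-2-[(2R)-2-methyl-10-phenyldecyl]cyclopropyl]methanol; 10 but-3-enoic acid
Product: 11 [(1S,2R)-2-methyl-2-[(2R)-2-methyl-10-phenyldecyl]cyclopropyl]methyl but-3-enoate
Conditions: DCC, DMAP (5 mol %), CH2Cl2, 0 °C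
Reagents that add atoms: none
Why: Steglich esterification at 0 °C should acylate the primary alcohol without moving the β,γ double bond into conjugation.

Step 9
Reactants: 11 [(1S,2R)-2-methyl-2-[(2R)-2-methyl-10-phenyldecyl]cyclopropyl]methyl but-3-enoate
Product: 12 [(1S,2R)-2-methyl-2-[(2R)-2-methyl-10-phenyldecyl]cyclopropyl]methyl 2-(1,2,4-trioxolan-3-yl)acetate (ozonide, both epimers at the trioxolane carbon)
Conditions: O3 (1 equiv), CH2Cl2, −78 °C; N2 purge; warm to 0 °C; rapid chromatography
Reagents that add atoms: ozone, [O-][O+]=O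
Why: Ozonolysis in a non-participating solvent should give the secondary ozonide by recombination of the carbonyl oxide with formaldehyde (Criegee mechanism); the terminal alkene reacts far faster than the alkylbenzene ring or the cyclopropane, and the epimer mixture is of no consequence because step 10 erases that center.

Step 10
Reactants: 12 ozonide ester (both epimers)
Product: 14 cis-fused peroxy-lactone (δ-lactone of 2-[(3S,4R,6R)-4-(hydroxymethyl)-6-methyl-6-[(2R)-2-methyl-10-phenyldecyl]-1,2-dioxan-3-yl]acetic acid), via peroxycarbenium triflate 13 (not isolated)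
Conditions: TMSOTf (0.2 equiv), 4 Å MS, CH2Cl2, −78 °C → −30 °C; pyridine quench
Reagents that add atoms: none
Why: Proposed new method: TMSOTf should silylate the ether oxygen of ozonide 12 and open the ring at the more substituted carbon to peroxycarbenium 13 (both ozonide epimers give the same ion, so the mixture is funnelled), in which C3 is held by the ester tether over the C4–C6 edge of the cyclopropane. The strained C4–C6 σ bond then adds across the C3–O–O unit: C3 bonds to C4 (6-exo closure of the δ-lactone) and the distal peroxide oxygen O1 captures the charge developing at tertiary C6 (six-membered 1,2-dioxane closure, 6-endo with respect to the displaced σ bond), after which the O–CH2–OSiMe3 group falls apart to formaldehyde and TMSOTf. The closest known reaction types are the Lewis-acid [3+2] annulation of peroxycarbenium ions, generated from silyl peroxyacetals or ozonides, with alkenes to 1,2-dioxolanes and the stereospecific electrophilic 1,3-addition to cyclopropanes; here the cyclopropane σ bond takes the part of the alkene π bond. C4 should keep the configuration installed in step 7 because the electrophile enters at the bond edge (retention), C6 should be formed with retention because O1 sits on the same edge and collapses onto the lobe that C4 vacates before the C5–C6 bond can rotate, and C3 is set cis to the C4 arm because the lactone tether delivers it with its CH2 arm on the face of the CH2O arm. The step needs attack at the substituted C4 corner instead of the intrinsically preferred CH2 corner, and ionisation of the ozonide instead of its fragmentation; the first is secured by the tether (a six-membered lactone can form only through C4) and the tertiary character of C6, the second by the low temperature and the preference for the secondary over the primary cation.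

Step 11
Reactants: 14 cis-fused peroxy-lactone
Product: 15 methyl 2-[(3S,4R,6R)-4-(hydroxymethyl)-6-methyl-6-[(2R)-2-methyl-10-phenyldecyl]-1,2-dioxan-3-yl]acetate
Conditions: K2CO3 (0.2 equiv), MeOH, 0 °C
Reagents that add atoms: methanol, CO
Why: Base-catalysed transesterification in methanol should open the δ-lactone to the hydroxy methyl ester at 0 °C, conditions under which the β-peroxy ester is expected to survive.

Step 12
Reactants: 15 hydroxymethyl ester
Product: 17 methyl 2-[(3S,4S,6R)-4-(iodomethyl)-6-methyl-6-[(2R)-2-methyl-10-phenyldecyl]-1,2-dioxan-3-yl]acetate, via mesylate 16 (not isolated)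
Conditions: MsCl, Et3N, CH2Cl2, 0 °C; then NaI, acetone, 45 °C
Reagents that add atoms: sodium iodide, [Na+].[I-]
Why: Mesylation followed by Finkelstein SN2 displacement at the primary carbon should give the iodide without touching the dialkyl peroxide or any stereocenter.

Step 13
Reactants: 17 iodomethyl ester
Product: 18 methyl 2-[(3S,4S,6R)-4,6-dimethyl-6-[(2R)-2-methyl-10-phenyldecyl]-1,2-dioxan-3-yl]acetate
Conditions: Bu3SnH, AIBN (10 mol %), benzene, 80 °C
Reagents that add atoms: none
Why: Tin hydride radical-chain reduction of the primary iodide should unveil the C4 methyl group; dialkyl peroxides tolerate these conditions and the exocyclic primary radical has no geometrically favourable path to the O–O bond.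

Step 14
Reactants: 18 methyl ester
Product: 19 2-[(3S,4S,6R)-4,6-dimethyl-6-[(2R)-2-methyl-10-phenyldecyl]-1,2-dioxan-3-yl]acetic acid (target)
Conditions: LiOH, THF/H2O (3:1), 0 °C → rt; then 1 M HCl to pH 3
Reagents that add atoms: lithium hydroxide, [Li+].[OH-]
Why: Saponification of the methyl ester at low temperature should free the acid; mild hydroxide is the usual final step for 1,2-dioxane-3-acetates and should not open the ring.

**Compound list**

1 | (R)-citronellal, (3R)-3,7-dimethyloct-6-enal | C[C@H](CCC=C(C)C)CC=O | starting material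
2 | 6-phenylhex-1-ene | C=CCCCCc1ccccc1 | starting material
3 | (3R,6E)-3-methyl-11-phenylundec-6-enal | C[C@H](CC/C=C/CCCCc1ccccc1)CC=O | intermediate
4 | (3R)-3-methyl-11-phenylundecanal | C[C@H](CCCCCCCCc1ccccc1)CC=O | intermediate
5 | (4R)-4-methyl-12-phenyldodec-1-yne | C[C@H](CCCCCCCCc1ccccc1)CC#C | intermediate
6 | methyl (5R)-5-methyl-13-phenyltridec-2-ynoate | C[C@H](CCCCCCCCc1ccccc1)CC#CC(=O)OC | intermediate
7 | methyl (2Z,5R)-3,5-dimethyl-13-phenyltridec-2-enoate | C[C@H](CCCCCCCCc1ccccc1)C/C(C)=C\C(=O)OC | intermediate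
8 | (2Z,5R)-3,5-dimethyl-13-phenyltridec-2-en-1-ol | C[C@H](CCCCCCCCc1ccccc1)C/C(C)=C\CO | intermediate
9 | [(1S,2R)-2-methyl-2-[(2R)-2-methyl-10-phenyldecyl]cyclopropyl]methanol | C[C@H](CCCCCCCCc1ccccc1)C[C@]1(C)C[C@@H]1CO | intermediate
10 | but-3-enoic acid | C=CCC(=O)O | starting material
11 | [(1S,2R)-2-methyl-2-[(2R)-2-methyl-10-phenyldecyl]cyclopropyl]methyl but-3-enoate | C[C@H](CCCCCCCCc1ccccc1)C[C@]1(C)C[C@@H]1COC(=O)CC=C | intermediate
12 | [(1S,2R)-2-methyl-2-[(2R)-2-methyl-10-phenyldecyl]cyclopropyl]methyl 2-(1,2,4-trioxolan-3-yl)acetate (both epimers at the trioxolane carbon) | C[C@H](CCCCCCCCc1ccccc1)C[C@]1(C)C[C@@H]1COC(=O)CC2OCOO2 | intermediate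
13 | ring-opened peroxycarbenium triflate of 12 (O-silylated on the formaldehyde-derived oxygen) | C[C@H](CCCCCCCCc1ccccc1)C[C@]1(C)C[C@@H]1COC(=O)CC=[O+]OCO[Si](C)(C)C.[O-]S(=O)(=O)C(F)(F)F | intermediate
14 | cis-fused peroxy-lactone: δ-lactone of 2-[(3S,4R,6R)-4-(hydroxymethyl)-6-methyl-6-[(2R)-2-methyl-10-phenyldecyl]-1,2-dioxan-3-yl]acetic acid | C[C@H](CCCCCCCCc1ccccc1)C[C@]1(C)C[C@@H]2COC(=O)C[C@@H]2OO1 | intermediate
15 | methyl 2-[(3S,4R,6R)-4-(hydroxymethyl)-6-methyl-6-[(2R)-2-methyl-10-phenyldecyl]-1,2-dioxan-3-yl]acetate | C[C@H](CCCCCCCCc1ccccc1)C[C@]1(C)C[C@H](CO)[C@H](CC(=O)OC)OO1 | intermediate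
16 | methyl 2-[(3S,4R,6R)-6-methyl-4-[(methylsulfonyloxy)methyl]-6-[(2R)-2-methyl-10-phenyldecyl]-1,2-dioxan-3-yl]acetate | C[C@H](CCCCCCCCc1ccccc1)C[C@]1(C)C[C@H](COS(C)(=O)=O)[C@H](CC(=O)OC)OO1 | intermediate
17 | methyl 2-[(3S,4S,6R)-4-(iodomethyl)-6-methyl-6-[(2R)-2-methyl-10-phenyldecyl]-1,2-dioxan-3-yl]acetate | C[C@H](CCCCCCCCc1ccccc1)C[C@]1(C)C[C@H](CI)[C@H](CC(=O)OC)OO1 | intermediate
18 | methyl 2-[(3S,4S,6R)-4,6-dimethyl-6-[(2R)-2-methyl-10-phenyldecyl]-1,2-dioxan-3-yl]acetate | C[C@H](CCCCCCCCc1ccccc1)C[C@]1(C)C[C@H](C)[C@H](CC(=O)OC)OO1 | intermediate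
19 | 2-[(3S,4S,6R)-4,6-dimethyl-6-[(2R)-2-methyl-10-phenyldecyl]-1,2-dioxan-3-yl]acetic acid | C[C@H](CCCCCCCCc1ccccc1)C[C@]1(C)C[C@H](C)[C@H](CC(=O)O)OO1 | target

**Totals and risks**

Total step count: 14. Longest linear sequence: 14 steps (1 → 19).

Steps most likely to fail:

1. Step 10 (Proposed new method).
   - What may go wrong: Lewis-acid fragmentation of the ozonide or proton loss from the peroxycarbenium ion before C–C bond formation; attack at the CH2 corner of the cyclopropane; rotation of the C6 cation before capture, eroding configuration at C6 (if capture instead occurred cleanly with inversion, the E isomer of 8 would be the correcting precursor).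
   - Fallback with known chemistry, setting out from 5 and coming back at 18:
     - Markovnikov hydrobromination of 5 (B-bromo-9-borabicyclo[3.3.1]nonane, then AcOH) should give (4R)-2-bromo-4-methyl-12-phenyldodec-1-ene F1.
     - Negishi coupling (Pd(PPh3)4) of F1 with {(2R)-3-[tert-butyl(dimethyl)silyl]oxy-2-methylpropyl}zinc iodide F2, made from the Roche-ester-derived iodide and zinc, should give tert-butyl{[(2S,6R)-2,6-dimethyl-4-methylidene-14-phenyltetradecyl]oxy}dimethylsilane F3.
     - Fluoride desilylation should give (2S,6R)-2,6-dimethyl-4-methylidene-14-phenyltetradecan-1-ol F4, and Dess–Martin oxidation (2S,6R)-2,6-dimethyl-4-methylidene-14-phenyltetradecanal F5.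
     - Wittig reaction with methyl (triphenylphosphoranylidene)acetate should give methyl (2E,4S,8R)-4,8-dimethyl-6-methylidene-16-phenylhexadec-2-enoate F6.
     - Mukaiyama–Isayama hydroperoxysilylation (Co(acac)2, O2, Et3SiH) should give methyl (2E,4S,8R)-4,6,8-trimethyl-16-phenyl-6-[(triethylsilyl)peroxy]hexadec-2-enoate F7.
     - Desilylation (HCl, MeOH) and amine-mediated intramolecular oxa-Michael addition should close the 1,2-dioxane to 18, to be separated from its C3 and C6 diastereomers, since this route does not control C6.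

2. Step 9.
   - What may go wrong: the ozonide carries acidic hydrogens next to the ester and may fragment on isolation, or ozone may over-oxidise the substrate.
   - Fallback, setting out from 9 and coming back at 14, replaces the ozonide by a silyl peroxyacetal as the peroxycarbenium source:
     - Transesterification of 9 with methyl 3,3-dimethoxypropanoate (Bu2SnO cat., toluene) should give [(1S,2R)-2-methyl-2-[(2R)-2-methyl-10-phenyldecyl]cyclopropyl]methyl 3,3-dimethoxypropanoate F8.
     - Acid-catalysed exchange with H2O2 should give the 3-hydroperoxy-3-methoxypropanoate F9.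
     - Silylation (Et3SiOTf, 2,6-lutidine) should give the 3-methoxy-3-[(triethylsilyl)peroxy]propanoate F10.
     - TMSOTf should then ionise F10 with loss of methoxide and deliver 14 by the same tethered annulation.

3. Step 11.
   - What may go wrong: re-lactonisation of the hydroxy ester on work-up, or base-induced retro-oxa-Michael opening that scrambles C3.
   - Fallback, setting out from 14 and coming back at 19:
     - Direct alkyl–oxygen scission of the lactone by iodide (NaI, Me3SiCl, MeCN, 0 °C) should give 2-[(3S,4S,6R)-4-(iodomethyl)-6-methyl-6-[(2R)-2-methyl-10-phenyldecyl]-1,2-dioxan-3-yl]acetic acid F11.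
     - Bu3SnH/AIBN should reduce F11 straight to 19, with no base at any stage; the price is the risk of iodide reducing the peroxide.

**Further compounds**

F1 | step 10 | (4R)-2-bromo-4-methyl-12-phenyldodec-1-ene | C[C@H](CCCCCCCCc1ccccc1)CC(Br)=C
F2 | step 10 | {(2R)-3-[tert-butyl(dimethyl)silyl]oxy-2-methylpropyl}zinc iodide | I[Zn]C[C@H](C)CO[Si](C)(C)C(C)(C)C
F3 | step 10 | tert-butyl{[(2S,6R)-2,6-dimethyl-4-methylidene-14-phenyltetradecyl]oxy}dimethylsilane | C[C@H](CCCCCCCCc1ccccc1)CC(=C)C[C@H](C)CO[Si](C)(C)C(C)(C)C
F4 | step 10 | (2S,6R)-2,6-dimethyl-4-methylidene-14-phenyltetradecan-1-ol | C[C@H](CCCCCCCCc1ccccc1)CC(=C)C[C@H](C)CO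
F5 | step 10 | (2S,6R)-2,6-dimethyl-4-methylidene-14-phenyltetradecanal | C[C@H](CCCCCCCCc1ccccc1)CC(=C)C[C@H](C)C=O
F6 | step 10 | methyl (2E,4S,8R)-4,8-dimethyl-6-methylidene-16-phenylhexadec-2-enoate | C[C@H](CCCCCCCCc1ccccc1)CC(=C)C[C@H](C)/C=C/C(=O)OC
F7 | step 10 | methyl (2E,4S,8R)-4,6,8-trimethyl-16-phenyl-6-[(triethylsilyl)peroxy]hexadec-2-enoate (both epimers at C6) | C[C@H](CCCCCCCCc1ccccc1)CC(C)(OO[Si](CC)(CC)CC)C[C@H](C)/C=C/C(=O)OC
F8 | step 9 | [(1S,2R)-2-methyl-2-[(2R)-2-methyl-10-phenyldecyl]cyclopropyl]methyl 3,3-dimethoxypropanoate | C[C@H](CCCCCCCCc1ccccc1)C[C@]1(C)C[C@@H]1COC(=O)CC(OC)OC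
F9 | step 9 | [(1S,2R)-2-methyl-2-[(2R)-2-methyl-10-phenyldecyl]cyclopropyl]methyl 3-hydroperoxy-3-methoxypropanoate | C[C@H](CCCCCCCCc1ccccc1)C[C@]1(C)C[C@@H]1COC(=O)CC(OC)OO
F10 | step 9 | [(1S,2R)-2-methyl-2-[(2R)-2-methyl-10-phenyldecyl]cyclopropyl]methyl 3-methoxy-3-[(triethylsilyl)peroxy]propanoate | C[C@H](CCCCCCCCc1ccccc1)C[C@]1(C)C[C@@H]1COC(=O)CC(OC)OO[Si](CC)(CC)CC
F11 | step 11 | 2-[(3S,4S,6R)-4-(iodomethyl)-6-methyl-6-[(2R)-2-methyl-10-phenyldecyl]-1,2-dioxan-3-yl]acetic acid | C[C@H](CCCCCCCCc1ccccc1)C[C@]1(C)C[C@H](CI)[C@H](CC(=O)O)OO1
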